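The route rests on the bond between C3 of ring B (the trisubstituted phenol ring; C3 is ortho to the oxygen on C4) and the methine C2' of the 1-arylpropan-2-yl arm. Both carbons are innately nucleophilic, so C2' is umpoled as a secondary pyridine-2-sulfonate made from (S)-propylene oxide. The key step exploits the ring B oxygen: it steers bromine–magnesium exchange of a 2,4-dibromophenyl benzyl ether to C3. Copper-catalysed displacement then forms the bond, sets C2' by inversion and keeps the C1 bromide. That bromide later joins a lactone from desymmetrised meso-2,3-dimethylsuccinic anhydride to build the pseudo-meso oxolane.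

Key step: step 4

Assumption: the sense of induction in step 6 follows the ligand enantiomer. The TADDOL-phosphoramidite antipode used is the one that sends the aryl group to the carbonyl next to the (S)-configured carbon of 11.

Labels:
- Ring A is the 4-hydroxyphenyl group on oxolane C2.
- Ring B is the phenol ring on oxolane C5. Its C1 bears the oxolane, C3 the arm and C4 the oxygen.
- Ring C is the 4-hydroxyphenyl group of the arm.
- The arm is C1' (CH2), C2' (CH) and C3' (CH3).

Step 1
Reactants: 1 1-(benzyloxy)-4-bromobenzene; 2 (S)-propylene oxide [(2S)-2-methyloxirane]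
Product: 4 (2S)-1-[4-(benzyloxy)phenyl]propan-2-ol, via 4-(benzyloxy)phenylmagnesium bromide 3 (not isolated)
Conditions: Mg, THF, 40 °C; then CuBr·SMe2 (10 mol %), 2, THF, −30 → 0 °C
Reagents that add atoms: none
Why: Copper-catalysed Grignard opening of a terminal epoxide (SN2 at the unsubstituted CH2) leaves the C–O stereocentre of 2 untouched, so 4 inherits the (S) configuration from the chiral pool.

Step 2
Reactants: 4 (2S)-1-[4-(benzyloxy)phenyl]propan-2-ol
Product: 5 (2S)-1-[4-(benzyloxy)phenyl]propan-2-yl pyridine-2-sulfonate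
Conditions: pyridine-2-sulfonyl chloride, Et3N, DMAP (cat.), CH2Cl2, 0 °C
Reagents that add atoms: pyridine-2-sulfonyl chloride, O=S(=O)(Cl)c1ccccn1
Why: O-Sulfonylation of a secondary alcohol breaks no bond at carbon, so the (S) centre is retained while the hydroxyl becomes a chelating leaving group.

Step 3
Reactants: 6 2,4-dibromophenol
Product: 7 1-(benzyloxy)-2,4-dibromobenzene
Conditions: BnBr, K2CO3, DMF, rt
Reagents that add atoms: benzyl bromide, BrCc1ccccc1
Why: Williamson ether synthesis on the acidic dibromophenol masks the ring B oxygen as a hydrogenolysable ether that can still chelate magnesium.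

Step 4
Reactants: 7 1-(benzyloxy)-2,4-dibromobenzene; 5 (2S)-1-[4-(benzyloxy)phenyl]propan-2-yl pyridine-2-sulfonate
Product: 9 1-(benzyloxy)-2-{(2R)-1-[4-(benzyloxy)phenyl]propan-2-yl}-4-bromobenzene, via [2-(benzyloxy)-5-bromophenyl]magnesium chloride 8 (not isolated)
Conditions: 7 (2 equiv), i-PrMgCl·LiCl, THF, 0 °C → rt; then Cu(OTf)2 (10 mol %), 5, THF, 0 °C → rt
Reagents that add atoms: none
Why: The benzyloxy oxygen on C4 of ring B chelates magnesium and stabilises the neighbouring carbanion, so halogen–magnesium exchange with the LiCl-complexed isopropyl Grignard reagent takes only the bromine at C3 (C2 of 7) and 8 keeps the bromine at C1. Cu(OTf)2 is reduced by 8 to a monovalent arylcuprate that attacks the sulfonate-bearing carbon of 5 from the rear (SN2-type oxidative addition to a trivalent alkylcopper species) and then releases 9 by reductive elimination with retention. The closest known reaction type is the copper-catalysed cross-coupling of Grignard reagents with secondary alkyl sulfonates, which like the diarylcuprate displacement of secondary tosylates runs with inversion. No ring is closed, and the one new stereocentre C2' is controlled by the stereocentre of 5 bought with 2, (S) in 5 becoming (R) in 9. The step needs substitution to win over E2 loss of a benzylic hydrogen and over participation by electron-rich ring C, which the soft and weakly basic cuprate, the non-ionising solvent, the low temperature and the magnesium-chelating pyridylsulfonyl leaving group should secure. It also needs the aryl bromide and the 2-bromopropane from the exchange to stay inert, which is expected because neither has a chelating leaving group and copper does not insert into aryl bromides under these conditions.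

Step 5
Reactants: 10 2,3-dimethylmaleic anhydride
Product: 11 meso-2,3-dimethylsuccinic anhydride [(3R,4S)-3,4-dimethyloxolane-2,5-dione]
Conditions: H2 (10 bar), Pd/C, EtOAc, rt
Reagents that add atoms: none
Why: Heterogeneous catalytic hydrogenation adds both hydrogens to one face of the tetrasubstituted alkene (syn addition), which gives only the cis, meso anhydride.

Step 6
Reactants: 1 1-(benzyloxy)-4-bromobenzene; 11 meso-2,3-dimethylsuccinic anhydride
Product: 14 (2R,3S)-4-[4-(benzyloxy)phenyl]-2,3-dimethyl-4-oxobutanoic acid, via 4-(benzyloxy)phenyllithium 12 (not isolated), via [4-(benzyloxy)phenyl]zinc triflate 13 (not isolated)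
Conditions: 1, n-BuLi, THF, −78 °C; Zn(OTf)2, −78 °C → rt; then 11, [Rh(cod)Cl]2 (4 mol %), TADDOL-derived dimethylphosphoramidite (8 mol %), THF, 50 °C
Reagents that add atoms: none
Why: Rhodium-catalysed enantioselective desymmetrisation of a meso anhydride with an arylzinc reagent (acyl C–O insertion of monovalent rhodium, transmetalation, reductive elimination) lets the chiral ligand pick one of the two enantiotopic carbonyl groups, and since the methine carbons are not touched their relative configuration comes from 11 and their absolute sense from the ligand.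

Step 7
Reactants: 14 (2R,3S)-4-[4-(benzyloxy)phenyl]-2,3-dimethyl-4-oxobutanoic acid
Product: 16 (3R,4S,5S)-5-[4-(benzyloxy)phenyl]-3,4-dimethyloxolan-2-one, via hydroxy acid 15 (not isolated)
Conditions: NaBH4, EtOH, −20 → 0 °C; then 2 M HCl, rt
Reagents that add atoms: none
Why: Felkin–Anh-controlled borohydride reduction of the aryl ketone followed by acid lactonisation should give the lactone with the aryl group trans to the neighbouring methyl, and a minor epimer is harmless because this benzylic centre is equilibrated again in step 9.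

Step 8
Reactants: 9 1-(benzyloxy)-2-{(2R)-1-[4-(benzyloxy)phenyl]propan-2-yl}-4-bromobenzene; 16 (3R,4S,5S)-5-[4-(benzyloxy)phenyl]-3,4-dimethyloxolan-2-one
Product: 18 (2R,3S,4S)-1-{4-(benzyloxy)-3-[(2R)-1-[4-(benzyloxy)phenyl]propan-2-yl]phenyl}-4-[4-(benzyloxy)phenyl]-4-hydroxy-2,3-dimethylbutan-1-one (in equilibrium with its cyclic hemiketal), via aryllithium 17 (not isolated)
Conditions: 9, n-BuLi, THF, −78 °C; then 16, THF, −78 °C
Reagents that add atoms: none
Why: Bromine–lithium exchange and single 1,2-addition of the aryllithium to the γ-lactone at low temperature stops at the tetrahedral lithium hemiketal, which opens on work-up to the γ-hydroxy ketone without touching the four existing stereocentres.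

Step 9
Reactants: 18 the γ-hydroxy ketone of step 8
Product: 20 (2S,3S,4R,5R)-2-[4-(benzyloxy)phenyl]-5-{4-(benzyloxy)-3-[(2R)-1-[4-(benzyloxy)phenyl]propan-2-yl]phenyl}-3,4-dimethyloxolane, via diol 19 (not isolated)
Conditions: NaBH4, MeOH/THF, 0 °C; then crude diol, TFA (20 mol %), CH2Cl2, 0 °C → rt
Reagents that add atoms: none
Why: Borohydride reduction and Brønsted acid cyclodehydration through para-benzyloxybenzylic cations let both benzylic C–O bonds ionise reversibly, so all diol epimers should funnel under thermodynamic control to the oxolane with each aryl group trans to its neighbouring methyl (2,3-trans, 3,4-cis, 4,5-trans) while C3 and C4 stay fixed.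

Step 10
Reactants: 20 the tribenzyl ether of step 9
Product: 21 4-[(2S,3S,4R,5R)-5-{4-hydroxy-3-[(2R)-1-(4-hydroxyphenyl)propan-2-yl]phenyl}-3,4-dimethyloxolan-2-yl]phenol (target)
Conditions: H2 (1 atm), Pd/C (10 %), EtOAc/EtOH, rt
Reagents that add atoms: none
Why: Catalytic hydrogenolysis under neutral conditions cleaves the three primary benzyl aryl ethers much faster than the hindered secondary benzylic C–O bonds of the oxolane, and no stereocentre is affected.

Compound list
1 | 1-(benzyloxy)-4-bromobenzene | Brc1ccc(OCc2ccccc2)cc1 | starting material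
2 | (S)-propylene oxide | C[C@H]1CO1 | starting material
3 | 4-(benzyloxy)phenylmagnesium bromide | Br[Mg]c1ccc(OCc2ccccc2)cc1 | intermediate
4 | (2S)-1-[4-(benzyloxy)phenyl]propan-2-ol | C[C@H](O)Cc1ccc(OCc2ccccc2)cc1 | intermediate
5 | (2S)-1-[4-(benzyloxy)phenyl]propan-2-yl pyridine-2-sulfonate | C[C@H](OS(=O)(=O)c1ccccn1)Cc1ccc(OCc2ccccc2)cc1 | intermediate
6 | 2,4-dibromophenol | Oc1ccc(Br)cc1Br | starting material
7 | 1-(benzyloxy)-2,4-dibromobenzene | Brc1ccc(OCc2ccccc2)c(Br)c1 | intermediate
8 | [2-(benzyloxy)-5-bromophenyl]magnesium chloride | Cl[Mg]c1cc(Br)ccc1OCc1ccccc1 | intermediate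
9 | 1-(benzyloxy)-2-{(2R)-1-[4-(benzyloxy)phenyl]propan-2-yl}-4-bromobenzene | Brc1ccc(OCc2ccccc2)c([C@H](C)Cc2ccc(OCc3ccccc3)cc2)c1 | intermediate
10 | 2,3-dimethylmaleic anhydride | CC1=C(C)C(=O)OC1=O | starting material
11 | meso-2,3-dimethylsuccinic anhydride, (3R,4S), cis | C[C@H]1C(=O)OC(=O)[C@H]1C | intermediate
12 | 4-(benzyloxy)phenyllithium | [Li]c1ccc(OCc2ccccc2)cc1 | intermediate
13 | [4-(benzyloxy)phenyl]zinc triflate | FC(F)(F)S(=O)(=O)O[Zn]c1ccc(OCc2ccccc2)cc1 | intermediate
14 | (2R,3S)-4-[4-(benzyloxy)phenyl]-2,3-dimethyl-4-oxobutanoic acid | C[C@@H](C(=O)O)[C@H](C)C(=O)c1ccc(OCc2ccccc2)cc1 | intermediate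
15 | (2R,3S,4S)-4-[4-(benzyloxy)phenyl]-4-hydroxy-2,3-dimethylbutanoic acid | C[C@@H](C(=O)O)[C@H](C)[C@H](O)c1ccc(OCc2ccccc2)cc1 | intermediate
16 | (3R,4S,5S)-5-[4-(benzyloxy)phenyl]-3,4-dimethyloxolan-2-one (3,4-cis, 4,5-trans) | C[C@@H]1[C@H](C)[C@@H](c2ccc(OCc3ccccc3)cc2)OC1=O | intermediate
17 | {4-(benzyloxy)-3-[(2R)-1-[4-(benzyloxy)phenyl]propan-2-yl]phenyl}lithium | [Li]c1ccc(OCc2ccccc2)c([C@H](C)Cc2ccc(OCc3ccccc3)cc2)c1 | intermediate
18 | (2R,3S,4S)-1-{4-(benzyloxy)-3-[(2R)-1-[4-(benzyloxy)phenyl]propan-2-yl]phenyl}-4-[4-(benzyloxy)phenyl]-4-hydroxy-2,3-dimethylbutan-1-one | C[C@@H](C(=O)c1ccc(OCc2ccccc2)c([C@H](C)Cc2ccc(OCc3ccccc3)cc2)c1)[C@H](C)[C@H](O)c1ccc(OCc2ccccc2)cc1 | intermediate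
19 | (1R,2R,3S,4S)-1-{4-(benzyloxy)-3-[(2R)-1-[4-(benzyloxy)phenyl]propan-2-yl]phenyl}-4-[4-(benzyloxy)phenyl]-2,3-dimethylbutane-1,4-diol (expected major C1 epimer drawn) | C[C@@H]([C@@H](O)c1ccc(OCc2ccccc2)c([C@H](C)Cc2ccc(OCc3ccccc3)cc2)c1)[C@H](C)[C@H](O)c1ccc(OCc2ccccc2)cc1 | intermediate
20 | (2S,3S,4R,5R)-2-[4-(benzyloxy)phenyl]-5-{4-(benzyloxy)-3-[(2R)-1-[4-(benzyloxy)phenyl]propan-2-yl]phenyl}-3,4-dimethyloxolane | C[C@@H]1[C@H](C)[C@@H](c2ccc(OCc3ccccc3)cc2)O[C@H]1c1ccc(OCc2ccccc2)c([C@H](C)Cc2ccc(OCc3ccccc3)cc2)c1 | intermediate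
21 | 4-[(2S,3S,4R,5R)-5-{4-hydroxy-3-[(2R)-1-(4-hydroxyphenyl)propan-2-yl]phenyl}-3,4-dimethyloxolan-2-yl]phenol | C[C@@H]1[C@H](C)[C@@H](c2ccc(O)cc2)O[C@H]1c1ccc(O)c([C@H](C)Cc2ccc(O)cc2)c1 | target

Total step count: 10. Longest linear sequence: 6 steps (1, 2, 4, 8, 9, 10 or 5, 6, 7, 8, 9, 10).

Steps most likely to fail

Step 4. Three things may go wrong:
- E2 elimination of the sulfonate to the propenylarene.
- Sluggish displacement by the hindered ortho-substituted arylcopper species.
- Partial loss of stereochemical fidelity through participation of ring C.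

The fallback sets out from 4 and from 8 (made from 7 as in step 4) and comes back at 9. It forms the same bond by carbonyl addition and sets C2' afterwards by catalyst control. Alcohol 4 is oxidised with Dess–Martin periodinane to 1-[4-(benzyloxy)phenyl]propan-2-one F1. Grignard reagent 8 adds to F1 in the presence of LaCl3·2LiCl to give racemic 2-[2-(benzyloxy)-5-bromophenyl]-1-[4-(benzyloxy)phenyl]propan-2-ol F2. Dehydration with p-TsOH under equilibrating conditions gives the conjugated alkene 1-(benzyloxy)-2-{(E)-1-[4-(benzyloxy)phenyl]prop-1-en-2-yl}-4-bromobenzene F3. Asymmetric hydrogenation with a chiral phosphinooxazoline complex [Ir(cod)(PHOX)]BArF, with the ligand enantiomer chosen for the (R) product, then gives 9.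

Step 9. Equilibration may stay incomplete, so that isomers with an aryl group cis to its neighbouring methyl are trapped. Alternatively, proton loss from the benzylic cations may scramble C3 and C4.

The fallback sets out from 16 and 17 and comes back at 20. It delivers ring B as a nucleophile to an aldehyde-level oxocarbenium ion, so that C5 is set kinetically. Lactone 16 is reduced with i-Bu2AlH at −78 °C to (3R,4S,5S)-5-[4-(benzyloxy)phenyl]-3,4-dimethyloxolan-2-ol F4. Benzenesulfinic acid and CaCl2 convert F4 into (2S,3S,4R)-2-[4-(benzyloxy)phenyl]-3,4-dimethyl-5-(phenylsulfonyl)oxolane F5. Aryllithium 17 is transmetalated with ZnBr2 to {4-(benzyloxy)-3-[(2R)-1-[4-(benzyloxy)phenyl]propan-2-yl]phenyl}zinc bromide F6. F6 ionises F5 and should add to the cation on the face opposite to the C3 and C4 methyl groups, which gives 20.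

Step 6. Discrimination of the enantiotopic carbonyl groups may be insufficient, or the centre alpha to the new ketone may epimerise at 50 °C.

The fallback sets out from 11 and comes back at 16. It replaces C–C desymmetrisation by organocatalytic alcoholysis.
- Methanolysis uses a dimeric cinchona alkaloid ether, (DHQD)2AQN or its quinine-derived counterpart, whichever opens the carbonyl next to the (R)-configured carbon. It gives (2S,3R)-4-methoxy-2,3-dimethyl-4-oxobutanoic acid F7.
- Oxalyl chloride gives methyl (2R,3S)-4-chloro-2,3-dimethyl-4-oxobutanoate F8.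
- Acylation of arylzinc 13 with F8, catalysed by Pd(PPh3)4 (Negishi type), gives methyl (2R,3S)-4-[4-(benzyloxy)phenyl]-2,3-dimethyl-4-oxobutanoate F9.
- NaBH4 reduction gives methyl (2R,3S,4S)-4-[4-(benzyloxy)phenyl]-4-hydroxy-2,3-dimethylbutanoate F10, which lactonises with acid to 16.

Further compounds
F1 | step 4 | 1-[4-(benzyloxy)phenyl]propan-2-one | CC(=O)Cc1ccc(OCc2ccccc2)cc1
F2 | step 4 | 2-[2-(benzyloxy)-5-bromophenyl]-1-[4-(benzyloxy)phenyl]propan-2-ol (racemic) | CC(O)(Cc1ccc(OCc2ccccc2)cc1)c1cc(Br)ccc1OCc1ccccc1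
F3 | step 4 | 1-(benzyloxy)-2-{(E)-1-[4-(benzyloxy)phenyl]prop-1-en-2-yl}-4-bromobenzene | C/C(=C\c1ccc(OCc2ccccc2)cc1)c1cc(Br)ccc1OCc1ccccc1
F4 | step 9 | (3R,4S,5S)-5-[4-(benzyloxy)phenyl]-3,4-dimethyloxolan-2-ol (anomers) | C[C@@H]1[C@H](C)[C@@H](c2ccc(OCc3ccccc3)cc2)OC1O
F5 | step 9 | (2S,3S,4R)-2-[4-(benzyloxy)phenyl]-3,4-dimethyl-5-(phenylsulfonyl)oxolane (C5 epimers) | C[C@@H]1[C@H](C)[C@@H](c2ccc(OCc3ccccc3)cc2)OC1S(=O)(=O)c1ccccc1
F6 | step 9 | {4-(benzyloxy)-3-[(2R)-1-[4-(benzyloxy)phenyl]propan-2-yl]phenyl}zinc bromide | Br[Zn]c1ccc(OCc2ccccc2)c([C@H](C)Cc2ccc(OCc3ccccc3)cc2)c1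
F7 | step 6 | (2S,3R)-4-methoxy-2,3-dimethyl-4-oxobutanoic acid | C[C@@H](C(=O)OC)[C@H](C)C(=O)O
F8 | step 6 | methyl (2R,3S)-4-chloro-2,3-dimethyl-4-oxobutanoate | C[C@@H](C(=O)OC)[C@H](C)C(=O)Cl
F9 | step 6 | methyl (2R,3S)-4-[4-(benzyloxy)phenyl]-2,3-dimethyl-4-oxobutanoate | C[C@@H](C(=O)OC)[C@H](C)C(=O)c1ccc(OCc2ccccc2)cc1
F10 | step 6 | methyl (2R,3S,4S)-4-[4-(benzyloxy)phenyl]-4-hydroxy-2,3-dimethylbutanoate | C[C@@H](C(=O)OC)[C@H](C)[C@H](O)c1ccc(OCc2ccccc2)cc1
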